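1. South-west cannot carry its 10 mM of electrophile through step 1. Each turn costs two nucleophile, one in the step and one taken up with the acid set free as protonated nucleophile (the constant of that binding times c(nucleophile) starts at 7200). So 11.0 mM of nucleophile pays for 5.50 mM of turns. The nucleophile, charged in excess, is therefore the limiting reagent.

| setting | south-west | north-west |
|---|---|---|
| electrophile | 10 mM | 10 mM |
| nucleophile | 11.0 mM | 22.0 mM |
| time | 4.0 min | 4.0 min |

    electrophile + nucleophile ⇌ acid set free + target (K1 = 29, k1 = 2.9 /M/s)
    nucleophile + acid set free ⇌ protonated nucleophile, settled at all times (K2 = 6.5 × 10⁵ /M)
    electrophile + target → side product (k3 = 0.81 /M/s)
    2 nucleophile → homo dimer (k4 = 3.8 /M/s)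

- a species is counted by the electrophile in it: one side product counts as two
- where a step has two of a species, its rate is k times that concentration squared, and two are used at each turn
- run time (south-west): 4.0 min

- part of the electrophile that has reacted at the end, south-west
- part of the electrophile that has reacted at the end, north-west
- what raising the concentration of nucleophile from its lowest to its highest value here does to the part of the electrophile that has reacted (changes below 5 percentage points count as none) (no change / it falls / it rises)

2. Turned round: the reacted part stays flat from south-west to north-west if the added nucleophile goes to homo dimer and buys no turns of step 1. So I count the turns a charge pays for.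

3. Setting step 3 and the way back aside, for each electrophile lost c(nucleophile) falls by two plus w·c(nucleophile)/c(electrophile). Here w = 2.62, two times the dimer constant over the constant of step 1. With b the charged ratio of nucleophile to electrophile, integrating to c(nucleophile) = 0 gives f = 1 − [2/(2 + (w − 1)b)]^(1/(w − 1)). For south-west f = 32.5%: this is the stall share, the part of the charged electrophile that passes step 1 before c(nucleophile) reaches zero in this reckoning. North-west has 46.8%, so it stands 14 percentage points from the flat case.

4. The forward half-life of electrophile by step 1 in south-west is 0.36 min, short against 4.0 min, so I put the stall at the start. Step 3 then joins electrophile and target, and ln(c(electrophile)/c(target)) grows by s(1 − 2f), where s = 1.94 is the step's constant times the charged electrophile times the time. I get 53.7% reacted in south-west and 71.3% in north-west, a rise of 18 points against the margin of 5 points.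

5. The forecast says 54%, 73% and it rises, on the ground that “doubling the nucleophile gives more target before the stall”. Its north-west value stands above mine.

6. The flask gives 53.8% in south-west and 71.0% in north-west: it rises, by 17 points. The difference in charged nucleophile is the main reason for that gap.

7. Homo dimer is a part of why south-west ends at 53.8%: the same flask run without that step reaches 78.9%. With w set to zero, the stall share of south-west reads 55.0% instead of 32.5%. In south-west the dimer step works early, with 95% of its turnover up to the end behind it after 0.400 min.

8. A neighbour flask is south-west charged with 27 mM of nucleophile, the other charge and the time held. There the stall share is 51.1% and I reckon 75.7% reacted; the computed flask gives 75.3%.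

The constants were chosen freely; the flask was simulated.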